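## Structural features

The target 12 is an isoflavone: a benzene ring (ring A) fused through the C4a–C8a bond to a 4H-pyran-4-one (ring C), with a 3,4,5-trimethoxyphenyl ring (ring B) on C3 and hydrogen on C2. Ring A carries a methoxy group on C6 and the only free hydroxyl on C7, while C5 and C8 are unsubstituted. O1 and O7 are therefore meta to each other, and C4a is ortho to O1 and para to O7. There is no stereocentre and no hindered axis, since ring B has no ortho substituent. The fragile sites are C2 of the pyranone (a vinylogous ester carbon that hydroxide or amines open), the reducible C2=C3 bond, the central 4'-methoxy group of ring B (the ether most easily lost to Lewis acids), and the single phenol that must be kept distinct from five methyl ether oxygens. The real difficulty is regiochemical: O7 must be told apart from O6, and the C4–C4a bond must be made at exactly one carbon of an electron-rich ring A while the equally electron-rich ring B is left alone. The key step exploits the fact that C4a is the least hindered and most nucleophilic carbon of ring A (para to O7, ortho to O1) and that C4 is at the acyl oxidation level. Ring C can therefore be closed last at the C4–C4a carbon–carbon bond, with the O1–C2=C3(ring B) enol ether already in place.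

## Logic of the disconnections

In one sentence: ring C is closed last at the C4–C4a carbon–carbon bond by intramolecular Friedel–Crafts acylation of 9, an aryl enol ether that already holds the O1–C2 bond. This sentence does not fit the usual routes, which close ring C at O1 or attach ring B to a finished chromone.

12 to 11: the O7–benzyl bond is cut. A benzyl ether keeps O7 distinct from the O6 methyl ether from the first step on and leaves O7 a strong para donor for the key step. The forward step must remove the benzyl group without reducing C2=C3.

11 to 8 (through 9 and 10): the C4–C4a bond is cut. This is the key disconnection. It opens ring C at carbon, removes the fused bicycle, and turns the regiochemical problem of ring A into a choice between the two carbons ortho to O1 that the tether can reach. The forward step needs an acyl cation at C4, an enol ether geometry that can equilibrate so that C4 faces ring A, and conditions that spare the benzyl ether.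

8 to 7 and 3: the O1–C2 bond is cut, here an intermolecular vinyl C–O bond and not a ring bond. This splits the molecule into a ring A phenol and a three-carbon acrylate that carries ring B, two pieces of similar size. The forward step needs the phenoxide to attack the β-carbon of 7 and displace the sulfonate.

7 to 6: the O–S bond of the enol sulfonate is cut. It only installs a leaving group on the oxygen of the formyl ester and demands O- over C-sulfonylation.

6 to 5: the C2–C3 bond (chromone numbering) is cut, between the benzylic carbon and a one-carbon formyl unit. This reduces the acrylate to an arylacetate and demands a clean crossed Claisen condensation.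

5 to 4: the ester O–C(tert-butyl) bond is cut. The tert-butyl ester is chosen so that the carboxyl group can later be freed by acid, not by hydroxide, which could add to the β-carbon of 8 and expel the phenoxide of 3.

3 to 1 (through 2): the aryl C–O bond of the phenol is traced to an aryl C–CHO bond. The oxygenation pattern of ring A, with O7 already benzylated, is thus bought in one commercial aldehyde. The forward step needs aryl, not hydride, migration in a peracid oxidation.

## Other disconnections considered

Alternative 1: This is the route that comes to mind first. The cuts are at O1–C2 and C2–C3, then at C4–C4a in the intermolecular sense. Forward, 4-methoxybenzene-1,3-diol A1 would be C-acylated with 4 under Friedel–Crafts conditions to give the deoxybenzoin 1-(2,4-dihydroxy-5-methoxyphenyl)-2-(3,4,5-trimethoxyphenyl)ethan-1-one A2. A formamide acetal would then insert C2 into A2, and ring C would close at O1 to give 12. On step count alone this plan is shorter. It is set aside for two reasons. It is the conventional closure at the heteroatom. The C–C bond that leads to A2 is also formed intermolecularly and needs a hot, strongly Lewis acidic medium, in which the 4'-methoxy group of ring B is the ether most at risk and the oxidation-prone A1 must choose between O- and C-acylation. In the chosen plan the same C4–C4a bond is made intramolecularly at or below room temperature, and the tether, not the reagent, fixes the site.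

Alternative 2: The cut is at C3–C1'. Forward, 7-(benzyloxy)-3-iodo-6-methoxy-4H-chromen-4-one A4 would be joined to (3,4,5-trimethoxyphenyl)boronic acid A5 by Suzuki–Miyaura coupling to give 11. A4 would itself have to be built from 1-[4-(benzyloxy)-2-hydroxy-5-methoxyphenyl]ethan-1-one A3 by enaminone formation and iodine-induced closure at O1. The plan therefore still closes ring C at the heteroatom, and A3 is a regioselectively benzylated ring A ketone that is not a simple article of commerce and would have to be made first. The coupling also runs in aqueous base, and the electrophilic C2 of the 3-iodochromone A4 is the position that base opens. The plan settles none of the ring A difficulty and is at least as long as the chosen route.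

Alternative 3: The cuts are at C8a–O1 and C4–C4a at once, with an aryne taking up both neighbouring substituents of ring A. Fluoride would convert 4-(benzyloxy)-5-methoxy-2-(trimethylsilyl)phenyl trifluoromethanesulfonate A6 into 4-(benzyloxy)-5-methoxybenzyne A7. The carboxylate of (E)-3-methoxy-2-(3,4,5-trimethoxyphenyl)prop-2-enoic acid A8 would add to A7, and the aryl anion would attack the ester carbonyl and open the four-membered ring to an ortho-acyl phenoxide. This phenoxide would displace the methoxide that A8 carries on its β-carbon to give 11 in one operation. The plan is attractive but fails on regiochemistry. A7 has only hydrogen beside the triple bond, and its two oxygen substituents are each meta to one aryne carbon and para to the other, with almost the same inductive effect. The carboxylate should therefore add to both ends, giving 11 together with the regioisomer 6-(benzyloxy)-7-methoxy-3-(3,4,5-trimethoxyphenyl)-4H-chromen-4-one A9 in comparable amounts. A9 differs from 11 only in which of O6 and O7 bears the benzyl group, so it should be difficult to remove. A6 would also cost four or five steps of its own. The chosen plan fixes the same two bonds one after the other, each with defined regiochemistry.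

Key step: step 6

Assumption: 1 and 4 are taken as commercial; conjugate bases formed by simple deprotonation (the enolate of 6, the phenoxide of 3) are treated as ionization states of the numbered compounds.
Assumption: 6 is drawn as its hydrogen-bonded (Z)-enol, the expected main tautomer of an α-formyl arylacetate; 7 to 10 are drawn as the (E) isomers expected from the sulfonylation, and this geometry is erased in step 6.

## Steps

Step 1
Reactants: 1 3-(benzyloxy)-4-methoxybenzaldehyde
Product: 3 3-(benzyloxy)-4-methoxyphenol, via aryl formate 2 (not isolated)
Conditions: mCPBA (1.3 equiv), CH2Cl2, 0 °C to rt; aq. NaHCO3 wash; then K2CO3 (0.1 equiv), MeOH, rt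
Reagents that add atoms: m-chloroperoxybenzoic acid (mCPBA), O=C(OO)c1cccc(Cl)c1
Why: Baeyer–Villiger (Dakin-type) oxidation, in which the electron-rich aryl group (para-methoxy) should migrate in preference to hydride to give formate 2. Mild methanolysis then frees phenol 3 and leaves the benzyl and methyl ethers untouched.

Step 2
Reactants: 4 2-(3,4,5-trimethoxyphenyl)acetic acid
Product: 5 tert-butyl 2-(3,4,5-trimethoxyphenyl)acetate
Conditions: tert-butyl 2,2,2-trichloroacetimidate (2 equiv), BF3·OEt2 (5 mol %), CH2Cl2/cyclohexane, rt
Reagents that add atoms: tert-butyl 2,2,2-trichloroacetimidate, CC(C)(C)OC(=N)C(Cl)(Cl)Cl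
Why: Acid-catalysed tert-butylation of a carboxylic acid by an imidate, a standard esterification that needs no base. The tert-butyl ester is chosen so that the carboxyl group can be freed later by acid.

Step 3
Reactants: 5 tert-butyl 2-(3,4,5-trimethoxyphenyl)acetate
Product: 6 tert-butyl (Z)-3-hydroxy-2-(3,4,5-trimethoxyphenyl)prop-2-enoate
Conditions: NaH (2.5 equiv), HCO2Me (5 equiv), THF, 0 °C to rt; then cold 1 M HCl
Reagents that add atoms: methyl formate, COC=O
Why: Crossed Claisen condensation (C-formylation) of the ester enolate with a formate that cannot enolize, driven by formation of the stabilized enolate of the product. The bulky tert-butyl ester should resist transesterification and self-condensation.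

Step 4
Reactants: 6 tert-butyl (Z)-3-hydroxy-2-(3,4,5-trimethoxyphenyl)prop-2-enoate
Product: 7 tert-butyl (E)-2-(3,4,5-trimethoxyphenyl)-3-(tosyloxy)prop-2-enoate
Conditions: TsCl (1.3 equiv), N-methylimidazole (1.5 equiv), Et3N (1.5 equiv), MeCN, 0 °C
Reagents that add atoms: p-toluenesulfonyl chloride (TsCl), Cc1ccc(cc1)S(=O)(=O)Cl
Why: O-Sulfonylation of the enol through the N-sulfonylimidazolium salt, which with an amine base should give mainly the (E) enol tosylate. The geometry does not matter because step 6 erases it.

Step 5
Reactants: 7 tert-butyl (E)-2-(3,4,5-trimethoxyphenyl)-3-(tosyloxy)prop-2-enoate; 3 3-(benzyloxy)-4-methoxyphenol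
Product: 8 tert-butyl (E)-3-[3-(benzyloxy)-4-methoxyphenoxy]-2-(3,4,5-trimethoxyphenyl)prop-2-enoate
Conditions: Cs2CO3 (1.2 equiv), MeCN, rt to 40 °C
Reagents that add atoms: none
Why: Nucleophilic vinylic substitution by addition–elimination: the phenoxide adds to the β-carbon of the acrylate and the resulting ester enolate expels tosylate. The hindered tert-butyl ester blocks attack at the carbonyl, and the step makes the O1–C2 bond of the target before ring C exists.

Step 6
Reactants: 8 tert-butyl (E)-3-[3-(benzyloxy)-4-methoxyphenoxy]-2-(3,4,5-trimethoxyphenyl)prop-2-enoate
Product: 11 7-(benzyloxy)-6-methoxy-3-(3,4,5-trimethoxyphenyl)-4H-chromen-4-one, via acrylic acid 9 (not isolated), via mixed trifluoroacetic anhydride 10 (not isolated)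
Conditions: TFA/CH2Cl2 (1:3), 0 °C to rt, then evaporation; TFAA (3 equiv), TfOH (10 mol %), CH2Cl2 (0.02 M), 0 °C to rt
Reagents that add atoms: none
Why: Trifluoroacetic acid ionizes the tert-butyl ester (loss of 2-methylpropene) to acid 9, trifluoroacetic anhydride converts 9 into mixed anhydride 10, and the catalytic triflic acid ionizes 10 to a β-aryloxy acylium ion. This ion is a vinylogous oxocarbenium (ArO+=CH–C(Ar')=C=O in one resonance form), so rotation about C2–C3 is easy and the (E) geometry of 8 should equilibrate to the form in which the acyl carbon C4 faces ring A. Ring C then closes by intramolecular Friedel–Crafts acylation, with C4 attacked by C4a, followed by rearomatization; the closest known reaction type is the acid-mediated cyclization of (E)-3-aryloxyacrylic acids to chromones. The closure forms a six-membered ring at a carbon–carbon bond: counted at the electrophile it is a 6-exo attack on the acyl carbon, whose C=O bond stays outside the ring, and counted at the nucleophile the C4a=C8a bond of ring A ends inside the new ring. No stereocentre is created and the enol ether geometry disappears into the ring. The step needs site selectivity between the two carbons ortho to O1: C4a is para to the benzyloxy oxygen O7 and unhindered, whereas the other carbon is flanked by O1 and O7 and would give a 1,2,3,4-tetrasubstituted ring, so attack para to O7 should dominate. Ring B cannot compete within the molecule, because attack at its ortho carbon would close a four-membered ring, and high dilution should suppress intermolecular acylation. The low acid loading at 0 °C is chosen to spare the benzyl ether.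

Step 7
Reactants: 11 7-(benzyloxy)-6-methoxy-3-(3,4,5-trimethoxyphenyl)-4H-chromen-4-one
Product: 12 7-hydroxy-6-methoxy-3-(3,4,5-trimethoxyphenyl)-4H-chromen-4-one
Conditions: H2 (1 atm), 10% Pd/C, EtOAc/THF, rt, stopped after one equivalent of H2
Reagents that add atoms: none
Why: Hydrogenolysis of the benzylic C–O bond on palladium, a standard deprotection to which the five methyl ethers are inert. The C2=C3 bond, part of a vinylogous ester conjugated to two aryl rings, should be reduced much more slowly.

## Compound list

1 | 3-(benzyloxy)-4-methoxybenzaldehyde | COc1ccc(C=O)cc1OCc1ccccc1 | starting material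
2 | 3-(benzyloxy)-4-methoxyphenyl formate | COc1ccc(OC=O)cc1OCc1ccccc1 | intermediate (not isolated)
3 | 3-(benzyloxy)-4-methoxyphenol | COc1ccc(O)cc1OCc1ccccc1 | intermediate
4 | 2-(3,4,5-trimethoxyphenyl)acetic acid | COc1cc(CC(=O)O)cc(OC)c1OC | starting material
5 | tert-butyl 2-(3,4,5-trimethoxyphenyl)acetate | COc1cc(CC(=O)OC(C)(C)C)cc(OC)c1OC | intermediate
6 | tert-butyl (Z)-3-hydroxy-2-(3,4,5-trimethoxyphenyl)prop-2-enoate | CC(C)(C)OC(=O)/C(=C\O)c1cc(OC)c(OC)c(OC)c1 | intermediate
7 | tert-butyl (E)-2-(3,4,5-trimethoxyphenyl)-3-(tosyloxy)prop-2-enoate | CC(C)(C)OC(=O)/C(c1cc(OC)c(OC)c(OC)c1)=C/OS(=O)(=O)c1ccc(C)cc1 | intermediate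
8 | tert-butyl (E)-3-[3-(benzyloxy)-4-methoxyphenoxy]-2-(3,4,5-trimethoxyphenyl)prop-2-enoate | CC(C)(C)OC(=O)/C(c1cc(OC)c(OC)c(OC)c1)=C/Oc1ccc(OC)c(OCc2ccccc2)c1 | intermediate
9 | (E)-3-[3-(benzyloxy)-4-methoxyphenoxy]-2-(3,4,5-trimethoxyphenyl)prop-2-enoic acid | OC(=O)/C(c1cc(OC)c(OC)c(OC)c1)=C/Oc1ccc(OC)c(OCc2ccccc2)c1 | intermediate (not isolated)
10 | (E)-3-[3-(benzyloxy)-4-methoxyphenoxy]-2-(3,4,5-trimethoxyphenyl)prop-2-enoic trifluoroacetic anhydride | FC(F)(F)C(=O)OC(=O)/C(c1cc(OC)c(OC)c(OC)c1)=C/Oc1ccc(OC)c(OCc2ccccc2)c1 | intermediate (not isolated)
11 | 7-(benzyloxy)-6-methoxy-3-(3,4,5-trimethoxyphenyl)-4H-chromen-4-one | COc1cc2c(=O)c(-c3cc(OC)c(OC)c(OC)c3)coc2cc1OCc1ccccc1 | intermediate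
12 | 7-hydroxy-6-methoxy-3-(3,4,5-trimethoxyphenyl)-4H-chromen-4-one | COc1cc2c(=O)c(-c3cc(OC)c(OC)c(OC)c3)coc2cc1O | target

## Step count and risks

Total step count: 7. Longest linear sequence: 6 steps (steps 2 to 7, from 4); step 1 is the one-step side branch that supplies 3.

Step 6 (key step). The most likely failures are three. The benzyl ether may ionize under the strong acid, followed by C-benzylation of the electron-rich rings. The ring closure may be slow, because the enol ether oxygen stabilizes the acylium ion and lowers its electrophilicity. The aryl enol ether may undergo acidolysis and return phenol 3 before acylation. The fallback gives up the closure at carbon and returns to the closure at O1. It sets out from 3 (with 4) and comes back at 11. Phenol 3 would be esterified with 4 (DCC, DMAP, CH2Cl2) to 3-(benzyloxy)-4-methoxyphenyl 2-(3,4,5-trimethoxyphenyl)acetate F1. A photo-Fries rearrangement (254 nm, MeCN) under neutral conditions should move the acyl group to the free ortho carbon para to the benzyloxy group, the para position being blocked by the methoxy group, and give 1-[4-(benzyloxy)-2-hydroxy-5-methoxyphenyl]-2-(3,4,5-trimethoxyphenyl)ethan-1-one F2. Heating F2 with N,N-dimethylformamide dimethyl acetal in toluene should give (E)-1-[4-(benzyloxy)-2-hydroxy-5-methoxyphenyl]-3-(dimethylamino)-2-(3,4,5-trimethoxyphenyl)prop-2-en-1-one F3, which cyclizes with loss of dimethylamine to 11.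

Step 5. The most likely failure is sulfonyl transfer: the hard phenoxide may attack sulfur instead of the β-carbon, cleave the S–O bond and return the enolate of 6. The fallback builds the vinyl ether first and adds ring B afterwards. It sets out from 3 and comes back at 8. Phenol 3 would add to tert-butyl propiolate (DABCO cat., CH2Cl2) to give tert-butyl (E)-3-[3-(benzyloxy)-4-methoxyphenoxy]prop-2-enoate F4. Bromination at the α-carbon (N-bromosuccinimide, CH2Cl2, 0 °C, then Et3N) should give tert-butyl (Z)-3-[3-(benzyloxy)-4-methoxyphenoxy]-2-bromoprop-2-enoate F5; competing bromination of ring A para to the benzyloxy group is the weak point here. Suzuki–Miyaura coupling of F5 with A5 (Pd(PPh3)4, K3PO4, dioxane/water, 80 °C) proceeds with retention and should give 8.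

Step 7. The most likely failure is over-reduction: the C2=C3 bond may be hydrogenated to the isoflavanone once the benzyl group is gone, or the hydrogenolysis may stall on the poorly soluble product. The fallback replaces reduction by Lewis acid cleavage with a cation scavenger. It sets out from 11 and comes back at 12. Treating 11 with BCl3 and pentamethylbenzene (CH2Cl2, −78 °C) should transfer the benzyl cation to the scavenger and leave dichloro{[6-methoxy-4-oxo-3-(3,4,5-trimethoxyphenyl)-4H-chromen-7-yl]oxy}borane F6, which aqueous work-up hydrolyses to 12. The low temperature is what protects the methyl ethers, the 4'-methoxy group in particular.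

## Further compounds

F1 | step 6 | 3-(benzyloxy)-4-methoxyphenyl 2-(3,4,5-trimethoxyphenyl)acetate | COc1ccc(OC(=O)Cc2cc(OC)c(OC)c(OC)c2)cc1OCc1ccccc1
F2 | step 6 | 1-[4-(benzyloxy)-2-hydroxy-5-methoxyphenyl]-2-(3,4,5-trimethoxyphenyl)ethan-1-one | COc1cc(C(=O)Cc2cc(OC)c(OC)c(OC)c2)c(O)cc1OCc1ccccc1
F3 | step 6 | (E)-1-[4-(benzyloxy)-2-hydroxy-5-methoxyphenyl]-3-(dimethylamino)-2-(3,4,5-trimethoxyphenyl)prop-2-en-1-one | CN(C)/C=C(\c1cc(OC)c(OC)c(OC)c1)C(=O)c1cc(OC)c(OCc2ccccc2)cc1O
F4 | step 5 | tert-butyl (E)-3-[3-(benzyloxy)-4-methoxyphenoxy]prop-2-enoate | CC(C)(C)OC(=O)/C=C/Oc1ccc(OC)c(OCc2ccccc2)c1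
F5 | step 5 | tert-butyl (Z)-3-[3-(benzyloxy)-4-methoxyphenoxy]-2-bromoprop-2-enoate | CC(C)(C)OC(=O)/C(Br)=C/Oc1ccc(OC)c(OCc2ccccc2)c1
F6 | step 7 | dichloro{[6-methoxy-4-oxo-3-(3,4,5-trimethoxyphenyl)-4H-chromen-7-yl]oxy}borane | COc1cc2c(=O)c(-c3cc(OC)c(OC)c(OC)c3)coc2cc1OB(Cl)Cl
A1 | alternative 1 | 4-methoxybenzene-1,3-diol | COc1ccc(O)cc1O
A2 | alternative 1 | 1-(2,4-dihydroxy-5-methoxyphenyl)-2-(3,4,5-trimethoxyphenyl)ethan-1-one | COc1cc(C(=O)Cc2cc(OC)c(OC)c(OC)c2)c(O)cc1O
A3 | alternative 2 | 1-[4-(benzyloxy)-2-hydroxy-5-methoxyphenyl]ethan-1-one | COc1cc(C(C)=O)c(O)cc1OCc1ccccc1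
A4 | alternative 2 | 7-(benzyloxy)-3-iodo-6-methoxy-4H-chromen-4-one | COc1cc2c(=O)c(I)coc2cc1OCc1ccccc1
A5 | alternative 2 | (3,4,5-trimethoxyphenyl)boronic acid | COc1cc(B(O)O)cc(OC)c1OC
A6 | alternative 3 | 4-(benzyloxy)-5-methoxy-2-(trimethylsilyl)phenyl trifluoromethanesulfonate | COc1cc(OS(=O)(=O)C(F)(F)F)c([Si](C)(C)C)cc1OCc1ccccc1
A7 | alternative 3 | 4-(benzyloxy)-5-methoxybenzyne | COC1=CC#CC=C1OCc1ccccc1
A8 | alternative 3 | (E)-3-methoxy-2-(3,4,5-trimethoxyphenyl)prop-2-enoic acid | CO/C=C(/C(=O)O)c1cc(OC)c(OC)c(OC)c1
A9 | alternative 3 | 6-(benzyloxy)-7-methoxy-3-(3,4,5-trimethoxyphenyl)-4H-chromen-4-one | COc1cc2occ(-c3cc(OC)c(OC)c(OC)c3)c(=O)c2cc1OCc1ccccc1
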